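**Retrosynthetic overview**

- The strategy rests on ring A (C4a, C5, C6, C7, C8, C8a): a benzene ring with hydroxyl groups at C5 and C8, para to each other, fused to the quinone ring B (C1–C4, C4a, C8a). C5–C8 and their two oxygens correspond to the four carbons and two carbonyl oxygens of succinic anhydride.
- The last disconnection is the Si–O bond of a tertiary triethylsilyl ether. Before it, ring A is cut at C4a–C5 and C8–C8a: a Diels–Alder reaction of 2,5-bis(trimethylsilyloxy)furan with the unsubstituted alkene of a 2-substituted 1,4-benzoquinone that already carries the whole (R,R) side chain.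
- The benzoquinone comes from a 2,5-dimethoxyphenyl precursor by oxidative demethylation, and the ester from (R)-2-methylbutanoic acid.
- The E-alkene comes from an alkyne by trans-reduction. The carbinol stereocentre and its C–C bond come from asymmetric alkynylation of 2,5-dimethoxybenzaldehyde with 2-methylbut-3-yn-2-ol.
- Ring order: ring B is present from the start as the dimethoxybenzene; ring A is formed in the penultimate step.

Key step: step 7

Assumption: with (S)-BINOL the alkynyl group is taken to add to the Re face of the aldehyde. Here this corresponds to the (R)-carbinol, because the 2,5-dimethoxyphenyl group outranks the alkynyl group. The configuration would be checked on the first intermediate (Mosher esters) and (R)-BINOL used if the sense were opposite.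

**Route**

Step 1
Reactants: 1 2,5-dimethoxybenzaldehyde; 2 2-methylbut-3-yn-2-ol
Product: 3 (R)-1-(2,5-dimethoxyphenyl)-4-methylpent-2-yne-1,4-diol
Conditions: InBr3 (10 mol %), (S)-BINOL (10 mol %), Cy2NMe (50 mol %), 2 (2 equiv), CH2Cl2, 40 °C
Reagents that add atoms: none
Why: Indium/BINOL-catalysed asymmetric alkynylation of an aromatic aldehyde, in which the trivalent indium BINOLate activates both the terminal alkyne and the aldehyde and the (S)-ligand should direct the alkynyl group to the Re face, setting the (R)-carbinol centre.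

Step 2
Reactants: 3 (R)-1-(2,5-dimethoxyphenyl)-4-methylpent-2-yne-1,4-diol
Product: 4 (R,E)-1-(2,5-dimethoxyphenyl)-4-methylpent-2-ene-1,4-diol
Conditions: NaAlH2(OCH2CH2OMe)2 (3 equiv), THF, 0 °C → rt; aq. KNaC4H4O6 (potassium sodium tartrate)
Reagents that add atoms: none
Why: Alkoxide-directed trans-hydroalumination of the propargylic alkoxide followed by protonolysis should give only the E-alkene, the carbinol centre is untouched, and the tertiary alkoxide is too poor a leaving group at this temperature for allene formation.

Step 3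
Reactants: 4 (R,E)-1-(2,5-dimethoxyphenyl)-4-methylpent-2-ene-1,4-diol; 5 (R)-2-methylbutanoic acid
Product: 6 (R,E)-1-(2,5-dimethoxyphenyl)-4-hydroxy-4-methylpent-2-en-1-yl (R)-2-methylbutanoate
Conditions: 5 (1.2 equiv), DCC (1.2 equiv), DMAP (10 mol %), CH2Cl2, 0 °C; chromatography on Et3N-deactivated silica
Reagents that add atoms: none
Why: Steglich esterification should acylate only the secondary alcohol, the tertiary one being too hindered, and the neutral conditions at 0 °C preserve the α-stereocentre of the acid and the ionisation-prone benzylic allylic C–O bond; no stereocentre is formed.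

Step 4
Reactants: 6 (R,E)-1-(2,5-dimethoxyphenyl)-4-hydroxy-4-methylpent-2-en-1-yl (R)-2-methylbutanoate
Product: 7 (R,E)-1-(2,5-dimethoxyphenyl)-4-methyl-4-(triethylsilyloxy)pent-2-en-1-yl (R)-2-methylbutanoate
Conditions: Et3SiOTf (1.3 equiv), 2,6-lutidine (2.5 equiv), CH2Cl2, −78 °C; aq. NaHCO3
Reagents that add atoms: triethylsilyl trifluoromethanesulfonate, CC[Si](CC)(CC)OS(=O)(=O)C(F)(F)F
Why: Silyl triflate silylation of a tertiary alcohol is fast at −78 °C, and the excess hindered base keeps the medium free of acid so that the benzylic allylic ester should not ionise.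

Step 5
Reactants: 7 (R,E)-1-(2,5-dimethoxyphenyl)-4-methyl-4-(triethylsilyloxy)pent-2-en-1-yl (R)-2-methylbutanoate
Product: 8 (R,E)-1-(3,6-dioxocyclohexa-1,4-dien-1-yl)-4-methyl-4-(triethylsilyloxy)pent-2-en-1-yl (R)-2-methylbutanoate
Conditions: (NH4)2Ce(NO3)6 (2.5 equiv), MeCN–H2O (3:1), 0 °C, 15 min; used without delay
Reagents that add atoms: water, O
Why: Oxidative demethylation of a hydroquinone dimethyl ether, in which two one-electron oxidations by tetravalent cerium and attack of water at the methoxy-bearing carbons release methanol and give the 1,4-benzoquinone, while the isolated alkene, the ester and the tertiary silyl ether should survive the short exposure.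

Step 6
Reactants: 9 succinic anhydride
Product: 10 2,5-bis(trimethylsilyloxy)furan
Conditions: Me3SiCl (2.4 equiv), Et3N (2.4 equiv), ZnCl2 (5 mol %), MeCN, rt → 45 °C; filtration under N2, distillation under reduced pressure
Reagents that add atoms: chlorotrimethylsilane, C[Si](C)(C)Cl
Why: Soft enolisation and double O-silylation of the anhydride gives the aromatic bis-silyl ketene acetal, a known preparation of this diene.

Step 7
Reactants: 8 (R,E)-1-(3,6-dioxocyclohexa-1,4-dien-1-yl)-4-methyl-4-(triethylsilyloxy)pent-2-en-1-yl (R)-2-methylbutanoate; 10 2,5-bis(trimethylsilyloxy)furan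
Product: 13 (R,E)-1-(5,8-dihydroxy-1,4-dioxo-1,4-dihydronaphthalen-2-yl)-4-methyl-4-(triethylsilyloxy)pent-2-en-1-yl (R)-2-methylbutanoate, via oxa-bridged bis-silyl ketal cycloadduct 11 (not isolated), via 4a,8a-dihydro tetraone 12 (not isolated)
Conditions: 10 (1.3 equiv), toluene, −20 °C → rt, N2, dark; then MeOH, pyridinium p-toluenesulfonate (cat.), 0 °C → rt
Reagents that add atoms: none
Why: Proposed new method: the closest known reaction type is the Diels–Alder addition of 2,5-bis(trimethylsilyloxy)furans to electron-poor alkenes and alkynes, which gives para-hydroquinones after opening of the oxygen bridge, and a quinone alkene is proposed here as the 2π partner because it is an even stronger enedione dienophile; the diene, its HOMO raised by four oxygen donors, should add suprafacially through its oxygen-bearing termini C2 and C5 to C5=C6 of 8 (which become C4a and C8a) in a normal-demand [4+2] cycloaddition that forms C4a–C5 and C8–C8a. Ring A is thereby closed as a six-membered carbocycle in cycloaddition mode, first as the oxygen-bridged bis-silyl ketal 11. Methanolysis of the two bridgehead Me3SiO groups collapses both ketals to carbonyl groups and opens the bridge to the 4a,8a-dihydro tetraone 12, whose two ring-fusion hydrogens, each flanked by two carbonyls, are lost by double enolisation to give the naphthazarin at unchanged oxidation level. No new stereocentre survives, since the four sp3 centres of 11 (an endo/exo and facial mixture) are erased on aromatisation and the two side-chain centres take no part. The step needs site selectivity between the two quinone alkenes, secured by the branched acyloxyalkyl group that makes C2=C3 trisubstituted and shielded, while the symmetric diene raises no regiochemical question. It also needs cycloaddition to win over Mukaiyama–Michael addition through furan C3 and over electron transfer, which a non-polar solvent, low temperature and the absence of any Lewis acid should secure, and a small excess of diene with the quench delayed until 8 is consumed should prevent a second annulation on the product.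

Step 8
Reactants: 13 (R,E)-1-(5,8-dihydroxy-1,4-dioxo-1,4-dihydronaphthalen-2-yl)-4-methyl-4-(triethylsilyloxy)pent-2-en-1-yl (R)-2-methylbutanoate
Product: 14 (R,E)-1-(5,8-dihydroxy-1,4-dioxo-1,4-dihydronaphthalen-2-yl)-4-hydroxy-4-methylpent-2-en-1-yl (R)-2-methylbutanoate (CNP0265539.1)
Conditions: HF·pyridine, pyridine, THF, 0 °C → rt
Reagents that add atoms: none
Why: Fluoride cleavage of the tertiary triethylsilyl ether under pyridine buffering should leave the allylic ester, the naphthazarin and the tertiary allylic alcohol intact, and no stereocentre is touched.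

**Compound list**

1 | 2,5-dimethoxybenzaldehyde | COc1ccc(OC)c(C=O)c1 | starting material
2 | 2-methylbut-3-yn-2-ol | CC(C)(O)C#C | starting material
3 | (R)-1-(2,5-dimethoxyphenyl)-4-methylpent-2-yne-1,4-diol | O[C@H](C#CC(C)(C)O)c1cc(OC)ccc1OC | intermediate
4 | (R,E)-1-(2,5-dimethoxyphenyl)-4-methylpent-2-ene-1,4-diol | O[C@H](/C=C/C(C)(C)O)c1cc(OC)ccc1OC | intermediate
5 | (R)-2-methylbutanoic acid | CC[C@@H](C)C(=O)O | starting material
6 | (R,E)-1-(2,5-dimethoxyphenyl)-4-hydroxy-4-methylpent-2-en-1-yl (R)-2-methylbutanoate | CC[C@@H](C)C(=O)O[C@H](/C=C/C(C)(C)O)c1cc(OC)ccc1OC | intermediate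
7 | (R,E)-1-(2,5-dimethoxyphenyl)-4-methyl-4-(triethylsilyloxy)pent-2-en-1-yl (R)-2-methylbutanoate | CC[C@@H](C)C(=O)O[C@H](/C=C/C(C)(C)O[Si](CC)(CC)CC)c1cc(OC)ccc1OC | intermediate
8 | (R,E)-1-(3,6-dioxocyclohexa-1,4-dien-1-yl)-4-methyl-4-(triethylsilyloxy)pent-2-en-1-yl (R)-2-methylbutanoate | CC[C@@H](C)C(=O)O[C@H](/C=C/C(C)(C)O[Si](CC)(CC)CC)C1=CC(=O)C=CC1=O | intermediate
9 | succinic anhydride | O=C1CCC(=O)O1 | starting material
10 | 2,5-bis(trimethylsilyloxy)furan | C[Si](C)(C)Oc1ccc(O[Si](C)(C)C)o1 | intermediate
11 | oxa-bridged cycloadduct: (R,E)-1-[5,8-epoxy-1,4-dioxo-5,8-bis(trimethylsilyloxy)-1,4,4a,5,8,8a-hexahydronaphthalen-2-yl]-4-methyl-4-(triethylsilyloxy)pent-2-en-1-yl (R)-2-methylbutanoate, mixture at the four new sp3 centres | CC[C@@H](C)C(=O)O[C@H](/C=C/C(C)(C)O[Si](CC)(CC)CC)C1=CC(=O)C2C(C1=O)C1(O[Si](C)(C)C)C=CC2(O[Si](C)(C)C)O1 | intermediate (not isolated)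
12 | 4a,8a-dihydro tetraone: (R,E)-4-methyl-1-(1,4,5,8-tetraoxo-1,4,4a,5,8,8a-hexahydronaphthalen-2-yl)-4-(triethylsilyloxy)pent-2-en-1-yl (R)-2-methylbutanoate | CC[C@@H](C)C(=O)O[C@H](/C=C/C(C)(C)O[Si](CC)(CC)CC)C1=CC(=O)C2C(C1=O)C(=O)C=CC2=O | intermediate (not isolated)
13 | (R,E)-1-(5,8-dihydroxy-1,4-dioxo-1,4-dihydronaphthalen-2-yl)-4-methyl-4-(triethylsilyloxy)pent-2-en-1-yl (R)-2-methylbutanoate | CC[C@@H](C)C(=O)O[C@H](/C=C/C(C)(C)O[Si](CC)(CC)CC)C1=CC(=O)c2c(O)ccc(O)c2C1=O | intermediate
14 | (R,E)-1-(5,8-dihydroxy-1,4-dioxo-1,4-dihydronaphthalen-2-yl)-4-hydroxy-4-methylpent-2-en-1-yl (R)-2-methylbutanoate | CC[C@@H](C)C(=O)O[C@H](/C=C/C(C)(C)O)C1=CC(=O)c2c(O)ccc(O)c2C1=O | target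

**Step count and risks**

Total step count: 8 (seven on the main line plus one for the diene). Longest linear sequence: 7 steps (steps 1, 2, 3, 4, 5, 7, 8).

Steps most likely to fail:

1. Step 7 (bears the label). The silyl ketene acetal diene may react with the quinone by conjugate addition through its C3 carbon or by electron transfer instead of by cycloaddition, or a second annulation may follow premature aromatisation. The fallback uses known chemistry, a Diels–Alder reaction of a silyloxy cyclohexadiene with a quinone followed by Alder–Rickert loss of ethylene; it sets out from 8 and comes back at 13. Quinone 8 would be heated gently in toluene with 1,4-bis(trimethylsilyloxy)cyclohexa-1,3-diene F1 (from cyclohexane-1,4-dione, LiN(iPr)2 and Me3SiCl), which adds at the unsubstituted alkene to give the bicyclo[2.2.2]octene adduct F2. Et3N would enolise this to its hydroquinone tautomer F3, and Ag2O would oxidise that to the ethano-bridged quinone F4. Heating F4 in toluene at reflux should expel ethylene by retro-Diels–Alder reaction and give the 5,8-bis(trimethylsilyloxy)-1,4-naphthoquinone F5, whose aryl silyl ethers are removed with MeOH and catalytic pyridinium p-toluenesulfonate to give 13.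

2. Step 1. The electron-rich aldehyde with its coordinating ortho-methoxy group may give low conversion, insufficient enantioselectivity or the opposite facial sense. The fallback sets the centre by reduction instead of addition; it sets out from 1 and 2 and comes back at 3. The dilithium derivative of 2 (n-BuLi, 2 equiv, THF, −78 °C) would add to 1 to give the racemic diol F6. MnO2 in CH2Cl2 would oxidise only the benzylic propargylic alcohol to the ynone F7. Midland reduction with (S)-Alpine-Borane (B-isopinocampheyl-9-borabicyclo[3.3.1]nonane from (−)-α-pinene), in which the alkynyl group acts as the small substituent, should then give (R)-3.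

3. Step 5. The acidic aqueous tetravalent cerium medium may cause loss of the tertiary silyl ether and solvolysis at the allylic positions during the oxidation. The fallback changes the order so that no silyl ether is exposed to the oxidant; it sets out from 6 and comes back at 8. Hydroxy ester 6 would be oxidised directly with (NH4)2Ce(NO3)6 in MeCN–H2O at 0 °C to the hydroxy quinone F8, and its tertiary alcohol would then be silylated with Et3SiOTf and 2,6-lutidine in CH2Cl2 at −78 °C to give 8.

Further compounds
F1 | step 7 | 1,4-bis(trimethylsilyloxy)cyclohexa-1,3-diene | C[Si](C)(C)OC1=CC=C(O[Si](C)(C)C)CC1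
F2 | step 7 | bicyclo[2.2.2]octene Diels–Alder adduct of 8 (5,8-ethano-4a,5,8,8a-tetrahydro-1,4-naphthoquinone with Me3SiO at C5 and C8) | CC[C@@H](C)C(=O)O[C@H](/C=C/C(C)(C)O[Si](CC)(CC)CC)C1=CC(=O)C2C(C1=O)C1(O[Si](C)(C)C)C=CC2(O[Si](C)(C)C)CC1
F3 | step 7 | hydroquinone tautomer of F2 (5,8-ethano-5,8-dihydronaphthalene-1,4-diol with Me3SiO at C5 and C8) | CC[C@@H](C)C(=O)O[C@H](/C=C/C(C)(C)O[Si](CC)(CC)CC)c1cc(O)c2c(c1O)C1(O[Si](C)(C)C)C=CC2(O[Si](C)(C)C)CC1
F4 | step 7 | ethano-bridged quinone (5,8-ethano-5,8-dihydro-1,4-naphthoquinone with Me3SiO at C5 and C8) | CC[C@@H](C)C(=O)O[C@H](/C=C/C(C)(C)O[Si](CC)(CC)CC)C1=CC(=O)C2=C(C1=O)C1(O[Si](C)(C)C)C=CC2(O[Si](C)(C)C)CC1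
F5 | step 7 | (R,E)-1-[1,4-dioxo-5,8-bis(trimethylsilyloxy)-1,4-dihydronaphthalen-2-yl]-4-methyl-4-(triethylsilyloxy)pent-2-en-1-yl (R)-2-methylbutanoate | CC[C@@H](C)C(=O)O[C@H](/C=C/C(C)(C)O[Si](CC)(CC)CC)C1=CC(=O)c2c(O[Si](C)(C)C)ccc(O[Si](C)(C)C)c2C1=O
F6 | step 1 | racemic 1-(2,5-dimethoxyphenyl)-4-methylpent-2-yne-1,4-diol | OC(C#CC(C)(C)O)c1cc(OC)ccc1OC
F7 | step 1 | 1-(2,5-dimethoxyphenyl)-4-hydroxy-4-methylpent-2-yn-1-one | CC(C)(O)C#CC(=O)c1cc(OC)ccc1OC
F8 | step 5 | (R,E)-1-(3,6-dioxocyclohexa-1,4-dien-1-yl)-4-hydroxy-4-methylpent-2-en-1-yl (R)-2-methylbutanoate | CC[C@@H](C)C(=O)O[C@H](/C=C/C(C)(C)O)C1=CC(=O)C=CC1=O
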